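The data stem from a simulated flask with made-up constants.

In a one-step world each substrate that goes becomes target, and the fraction left tells the yield. These runs refuse that world.

| flask | substrate | reagent | temperature | remark | time |
|---|---|---|---|---|---|
| south-west | 0.30 M | 0.19 M | 20 °C | run made earlier |  |
| west | 0.30 M | 1.1 M | 48 °C | run made earlier |  |
| north-east | 0.54 M | 0.75 M | 20 °C | run made earlier |  |
| Wednesday's | 1.0 M | 0.750 M | 40 °C |  | 20 d |
| Monday's | 0.30 M | 0.500 M | 70 °C |  | 20 d |
| Friday's | 0.30 M | 0.750 M | 40 °C |  | 20 d |
| Tuesday's | 0.30 M | 0.750 M | 25 °C |  | 20 d |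
| Saturday's | 0.20 M | 1.50 M | 25 °C |  | 20 d |
| Thursday's | 1.0 M | 0.250 M | 70 °C |  | 20 d |

| run | time / d | target / % | substrate / % |
|---|---|---|---|
| south-west | 10.0 | 10.2 | 52.9 |
| south-west | 20.0 | 18.6 | 37.8 |
| south-west | 25.0 | 23.0 | 31.4 |
| south-west | 40.0 | 26.0 | 19.8 |
| west | 4.00 | 49.1 | 0 |
| west | 8.00 | 50.9 | 0.3 |
| west | 10.0 | 49.7 | 0 |
| west | 15.0 | 50.8 | 0 |
| north-east | 10.0 | 21.4 | 23.1 |
| north-east | 20.0 | 33.1 | 15.1 |
| north-east | 25.0 | 38.2 | 11.1 |
| north-east | 40.0 | 43.4 | 2.9 |

(each reading ± 1 percentage point)

- all flasks from highest to lowest amount of target, in percent of the substrate charged, at 20 d (Wednesday's / Monday's / Friday's / Tuesday's / Saturday's / Thursday's)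
- the amount of target, in percent of the substrate charged of the flask you put first, at 20 d
- the amount of target, in percent of the substrate charged of the flask you put last, at 20 d

In the west run substrate is down to 0 % at 4.00 d, and target averages 50.1 %. I call this the covered yield: target per substrate charged when [reagent] stands above [substrate].

I doubt Thursday's, and I have two ways to its target. The first carries the covered yield across as it is and gives 50.1 %. The second counts. If one reagent is used per substrate, as I assume, reagent is the limiting reagent in Thursday's and covers 25.0 % of the substrate, so the covered yield gives 12.5 %. The ways part by a factor of 4.01.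

The south-west run gives a hint of which one cheats. There reagent covers 63.3 % of the substrate, and by 25.0 d the substrate gone, 68.6 %, is already more than that. From then to 40.0 d, target gains 3 percentage points while substrate loses 12 points, a share of 25.9 %. Over the same stretch the north-east run, at the same temperature and with reagent charged above substrate, reads a share of 63.4 %, which reads higher. But each share is a ratio of differences of small readings with a scatter of 1 point on each, so the gap is a lean and not a proof. So I lean towards reagent being used up, and I take the first way to be the one that cheats: its plateau was read with [reagent] 3.67 times [substrate]. I put Thursday's last, near 12.5 %.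

The forecast differs. It gives Wednesday's > Monday's > Thursday's > Friday's > Tuesday's > Saturday's, with 50 % first and 41 % last, and holds that “reagent is evidently regenerated or catalytic”.

The flasks give Friday's > Tuesday's > Wednesday's > Saturday's > Monday's > Thursday's, with 49.6 % first and 12.9 % in Thursday's.

    substrate → side product A (k = 0.0200 h⁻¹, Ea = 111 kJ mol⁻¹)
    substrate + reagent ⇌ intermediate A (K = 2.40 L mol⁻¹, k = 0.240 L mol⁻¹ h⁻¹, Ea = 63.0 kJ mol⁻¹, ΔH = −19.0 kJ mol⁻¹)
    reagent + intermediate A → side product B (k = 0.0210 L mol⁻¹ h⁻¹, Ea = 71.0 kJ mol⁻¹)
    intermediate A → intermediate B (k = 0.0100 h⁻¹, Ea = 120 kJ mol⁻¹)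
    intermediate A → target (k = 0.0450 h⁻¹, Ea = 112 kJ mol⁻¹)
    intermediate B ⇌ intermediate C (K = 6.90, k = 0.0590 h⁻¹, Ea = 108 kJ mol⁻¹, ΔH = −41.0 kJ mol⁻¹)
    (constants at 40 °C)

Thursday's holds side product A at 83.1 % and still has reagent at 31.6 % of its charge, so my picture of reagent used to the end is not what stands there. Divided by its cover, Thursday's target comes to 51.6 %, beside the covered yield of 50.1 %.

In the repeat of Friday's with 1.2 M of substrate, reagent covers 62.5 %, so the covered yield gives 31.3 %. That flask gives 38.2 %, more than I reckon.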